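**Plan**

1. Enabling feature: ring A is an acylphloroglucinol, so C4–C4a–C8a–C8–C7–C6–C5 is an unbroken poly-β-carbonyl chain, and the ring C oxygen O1 sits on C8a, β to the C4 carbonyl. The bicycle is therefore one folded linear chain.
2. Retrosynthesis: O1–C8a (ring C) and C4a–C5 (ring A) are cut in one operation. This gives an open (S)-β-hydroxy ynone/(E)-β-methoxyacrylate in which C4a≡C8a masks the 1,3-diketone and C7(OMe)=C6 masks the β-keto ester; it already carries the 7-OMe and the 8-prenyl group.
3. The chain is cut at C4–C4a (acyl Sonogashira) into a C2–C4 acid chloride and a C4a–C5 enyne ester. The enyne ester is cut at C8–C8a (alkyne/allyl bromide coupling) and at C8–prenyl (γ-alkylation).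
4. Forward: fragment 1 (steps 1–3), fragment 2 (steps 4–6), union (step 7), release of the hydroxyl (step 8). In step 9 ring C closes first and ring A second.
5. Stereochemistry: C2 is set once, by asymmetric transfer hydrogenation of an aryl β-keto ester (step 4), and no later bond formation touches it. The chain carbon that becomes C8 is carried as both epimers because it ends as an sp2 ring carbon.

Key step: step 9

**Route**

Step 1
Reactants: 1 methyl (2E)-4-bromo-3-methoxybut-2-enoate; 2 ethynyltrimethylsilane
Product: 3 methyl (2E)-3-methoxy-6-(trimethylsilyl)hex-2-en-5-ynoate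
Conditions: CuI (10 mol%), K2CO3, n-Bu4NI (10 mol%), DMF, rt
Reagents that add atoms: none
Why: Copper-mediated coupling of a terminal alkyne with an allylic bromide; the copper acetylide of 2 should displace bromide directly because the SN2' path would break the push–pull enoate, and the E geometry of the methoxyacrylate is not touched.

Step 2
Reactants: 3 methyl (2E)-3-methoxy-6-(trimethylsilyl)hex-2-en-5-ynoate; 4 1-bromo-3-methylbut-2-ene (prenyl bromide)
Product: 5 methyl (2E)-3-methoxy-7-methyl-4-[(trimethylsilyl)ethynyl]octa-2,6-dienoate (racemic)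
Conditions: LDA, THF/DMPU, −78 °C; then 4, −78 to −40 °C
Reagents that add atoms: none
Why: Vinylogous (γ) alkylation of a β-alkoxy enoate dienolate; LDA removes the hydrogen that is both propargylic and γ to the ester, such dienolates alkylate at the γ carbon, the silyl group shields the alkyne terminus, and the new centre needs no control because it becomes C8 of ring A.

Step 3
Reactants: 5 methyl (2E)-3-methoxy-7-methyl-4-[(trimethylsilyl)ethynyl]octa-2,6-dienoate
Product: 6 methyl (2E)-4-ethynyl-3-methoxy-7-methylocta-2,6-dienoate (racemic)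
Conditions: TBAF, AcOH (1:1), THF, 0 °C
Reagents that add atoms: none
Why: Fluoride-mediated protodesilylation of an alkynylsilane; the acetic acid buffer should keep the medium too weakly basic to shift the doubly activated propargylic hydrogen to the allene.

Step 4
Reactants: 7 ethyl 3-(4-methoxyphenyl)-3-oxopropanoate
Product: 8 ethyl (3S)-3-hydroxy-3-(4-methoxyphenyl)propanoate
Conditions: RuCl(p-cymene)[(S,S)-TsDPEN] (1 mol%), HCO2H/Et3N (5:2), 30 °C
Reagents that add atoms: none
Why: Noyori asymmetric transfer hydrogenation of an aryl ketone; the (S,S)-ligand is chosen because the CH–π contact between the cymene ring and the anisyl group directs hydride to the face that gives the (S)-carbinol with aryl ketones, and this carbon is C2 of the target.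

Step 5
Reactants: 8 ethyl (3S)-3-hydroxy-3-(4-methoxyphenyl)propanoate
Product: 9 ethyl (3S)-3-[(tert-butyldimethylsilyl)oxy]-3-(4-methoxyphenyl)propanoate
Conditions: TBSCl, imidazole, DMF, rt
Reagents that add atoms: tert-butyldimethylsilyl chloride, CC(C)(C)[Si](C)(C)Cl
Why: Standard silylation of a secondary alcohol masks the hydroxyl so that the acid can later be activated as its chloride; the stereocentre is not involved.

Step 6
Reactants: 9 ethyl (3S)-3-[(tert-butyldimethylsilyl)oxy]-3-(4-methoxyphenyl)propanoate
Product: 10 (3S)-3-[(tert-butyldimethylsilyl)oxy]-3-(4-methoxyphenyl)propanoic acid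
Conditions: LiOH·H2O, THF/H2O, 0 °C to rt; then AcOH to pH 5
Reagents that add atoms: lithium hydroxide, [Li+].[OH-]
Why: Saponification of the ethyl ester; the TBS ether tolerates aqueous LiOH and the weakly acidic work-up should not ionise the p-methoxybenzylic C–O bond.

Step 7
Reactants: 10 (3S)-3-[(tert-butyldimethylsilyl)oxy]-3-(4-methoxyphenyl)propanoic acid; 6 methyl (2E)-4-ethynyl-3-methoxy-7-methylocta-2,6-dienoate
Product: 12 methyl (2E,9S)-9-[(tert-butyldimethylsilyl)oxy]-3-methoxy-9-(4-methoxyphenyl)-4-(3-methylbut-2-en-1-yl)-7-oxonon-2-en-5-ynoate (both C4 epimers), via acid chloride 11 (not isolated)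
Conditions: 1-chloro-N,N,2-trimethylprop-1-en-1-amine, CH2Cl2, 0 °C; then 6, Pd(PPh3)2Cl2 (2 mol%), CuI (4 mol%), Et3N (1.2 equiv), THF, 0 °C to rt
Reagents that add atoms: none
Why: Acid chloride formation under neutral conditions followed by acyl Sonogashira coupling (copper acetylide to acylpalladium, then reductive elimination) forms the C4–C4a bond; the ester, the enol ether and the silyl ether are inert and the amine is limited to near one equivalent to spare the acidic hydrogen next to the new ynone.

Step 8
Reactants: 12 methyl (2E,9S)-9-[(tert-butyldimethylsilyl)oxy]-3-methoxy-9-(4-methoxyphenyl)-4-(3-methylbut-2-en-1-yl)-7-oxonon-2-en-5-ynoate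
Product: 13 methyl (2E,9S)-9-hydroxy-3-methoxy-9-(4-methoxyphenyl)-4-(3-methylbut-2-en-1-yl)-7-oxonon-2-en-5-ynoate (both C4 epimers)
Conditions: HF·pyridine, pyridine, THF, 0 °C
Reagents that add atoms: none
Why: Buffered HF cleaves the secondary silyl ether without base, so the β-hydroxy ynone should be released without retro-aldol cleavage and without conjugate addition of an external nucleophile.

Step 9
Reactants: 13 methyl (2E,9S)-9-hydroxy-3-methoxy-9-(4-methoxyphenyl)-4-(3-methylbut-2-en-1-yl)-7-oxonon-2-en-5-ynoate
Product: 16 flowerine (2S)-5-hydroxy-7-methoxy-2-(4-methoxyphenyl)-8-(3-methylbut-2-en-1-yl)-2,3-dihydro-4H-chromen-4-one, via dihydropyranone 14 (not isolated), via dienone 15 (not isolated)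
Conditions: DBU (2.5 equiv), MeCN (0.01 M), 0 °C to rt; aq NH4Cl
Reagents that add atoms: none
Why: Proposed new method: the amidine equilibrates the doubly activated C8 hydrogen of 13 (ynone ⇌ allenone) and catalyses addition of the C2 hydroxyl to C8a, the β-carbon of the C4 ynone, to give dihydropyranone 14; deprotonation of 14 at C8 gives a cross-conjugated dienolate whose α-carbon C4a adds to the C5 ester carbonyl (intramolecular Claisen condensation), methoxide leaves to give dienone 15, and enolisation gives phenol 16. The closest known reaction types are the base- or gold-mediated cycloisomerisation of β-hydroxy ynones to 2,3-dihydro-4H-pyran-4-ones and the Claisen folding of 3,5,7-triketo esters to acylphloroglucinols; their tandem use on a chain masked as an ynone and an enol ether is what is new. Ring C closes by 6-endo-dig oxa-Michael addition (O1 to C8a) and ring A by 6-exo-trig attack of the enolate carbon C4a on the ester carbonyl C5, made irreversible by aromatisation. No stereocentre is created: C2 is that of step 4 and neither bond formation touches it, the C8 epimers converge because C8 becomes sp2, and the C4a centre of 15 is lost on enolisation. The step needs O1 to bond to C8a before any carbon–carbon closure and the 8-prenyl/7-methoxy/5-hydroxy pattern without isomers: C4a is not nucleophilic until the oxa-Michael addition has turned the ynone into a vinylogous ester, only C8a gives a six-membered ring with O1, only C4a can reach the ester through a six-membered transition state, and the 7-oxygen is already a methyl ether so it cannot lactonise onto C5. The (E)-methoxyacrylate places C8 cis to the ester as the closure requires, and a weak metal-free base at low temperature is chosen so that ring C closure should outrun retro-aldol cleavage.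

**Compound list**

1 | methyl (2E)-4-bromo-3-methoxybut-2-enoate | BrC/C(OC)=C\C(=O)OC | starting material
2 | ethynyltrimethylsilane | C#C[Si](C)(C)C | starting material
3 | methyl (2E)-3-methoxy-6-(trimethylsilyl)hex-2-en-5-ynoate | C[Si](C)(C)C#CC/C(OC)=C\C(=O)OC | intermediate
4 | 1-bromo-3-methylbut-2-ene (prenyl bromide) | CC(C)=CCBr | starting material
5 | methyl (2E)-3-methoxy-7-methyl-4-[(trimethylsilyl)ethynyl]octa-2,6-dienoate (racemic) | C[Si](C)(C)C#CC(CC=C(C)C)/C(OC)=C\C(=O)OC | intermediate
6 | methyl (2E)-4-ethynyl-3-methoxy-7-methylocta-2,6-dienoate (racemic) | C#CC(CC=C(C)C)/C(OC)=C\C(=O)OC | intermediate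
7 | ethyl 3-(4-methoxyphenyl)-3-oxopropanoate | CCOC(=O)CC(=O)c1ccc(OC)cc1 | starting material
8 | ethyl (3S)-3-hydroxy-3-(4-methoxyphenyl)propanoate | COc1ccc([C@@H](O)CC(=O)OCC)cc1 | intermediate
9 | ethyl (3S)-3-[(tert-butyldimethylsilyl)oxy]-3-(4-methoxyphenyl)propanoate | COc1ccc([C@@H](O[Si](C)(C)C(C)(C)C)CC(=O)OCC)cc1 | intermediate
10 | (3S)-3-[(tert-butyldimethylsilyl)oxy]-3-(4-methoxyphenyl)propanoic acid | COc1ccc([C@@H](O[Si](C)(C)C(C)(C)C)CC(=O)O)cc1 | intermediate
11 | (3S)-3-[(tert-butyldimethylsilyl)oxy]-3-(4-methoxyphenyl)propanoyl chloride (not isolated) | COc1ccc([C@@H](O[Si](C)(C)C(C)(C)C)CC(=O)Cl)cc1 | intermediate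
12 | methyl (2E,9S)-9-[(tert-butyldimethylsilyl)oxy]-3-methoxy-9-(4-methoxyphenyl)-4-(3-methylbut-2-en-1-yl)-7-oxonon-2-en-5-ynoate (both C4 epimers) | COc1ccc([C@@H](O[Si](C)(C)C(C)(C)C)CC(=O)C#CC(CC=C(C)C)/C(OC)=C\C(=O)OC)cc1 | intermediate
13 | methyl (2E,9S)-9-hydroxy-3-methoxy-9-(4-methoxyphenyl)-4-(3-methylbut-2-en-1-yl)-7-oxonon-2-en-5-ynoate (both C4 epimers) | COc1ccc([C@@H](O)CC(=O)C#CC(CC=C(C)C)/C(OC)=C\C(=O)OC)cc1 | intermediate
14 | methyl (2E)-3-methoxy-4-[(2S)-2-(4-methoxyphenyl)-4-oxo-3,4-dihydro-2H-pyran-6-yl]-7-methylocta-2,6-dienoate (not isolated) | COc1ccc([C@@H]2CC(=O)C=C(O2)C(CC=C(C)C)/C(OC)=C\C(=O)OC)cc1 | intermediate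
15 | (2S)-7-methoxy-2-(4-methoxyphenyl)-8-(3-methylbut-2-en-1-yl)-2,3-dihydro-4H-chromene-4,5(4aH)-dione, keto tautomer of 16 (not isolated) | COc1ccc([C@@H]2CC(=O)C3C(=O)C=C(OC)C(CC=C(C)C)=C3O2)cc1 | intermediate
16 | flowerine, (2S)-5-hydroxy-7-methoxy-2-(4-methoxyphenyl)-8-(3-methylbut-2-en-1-yl)-2,3-dihydro-4H-chromen-4-one | COc1ccc([C@@H]2CC(=O)c3c(O)cc(OC)c(CC=C(C)C)c3O2)cc1 | target

**Step count**

Total steps: 9. Longest linear sequence: 6 steps (steps 4, 5, 6, 7, 8, 9 from 7; equally steps 1, 2, 3, 7, 8, 9 from 1).

**Steps most likely to fail**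

1. Step 9 (proposed new method). The carbon–carbon closure onto the deactivated vinylogous-carbonate ester may be slow under conditions mild enough to avoid retro-aldol fragmentation of 13. Reversible opening of ring C by retro-oxa-Michael reaction could also erode enantiopurity. The fallback uses known chemistry and fixes the position of O1 with a fluorine substituent instead of the chain; it sets out from 9 and returns at 16.
   - Ester 9 is converted with MeNHOMe·HCl and i-PrMgCl (THF, −20 °C) into Weinreb amide F1.
   - Commercial 1-fluoro-3,5-dimethoxybenzene is lithiated at the position flanked by fluorine and methoxyl (n-BuLi, THF, −78 °C) and alkylated with 4 in the presence of CuBr·SMe2 to give prenyl fluoroarene F2.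
   - A second ortho-lithiation of F2 at the remaining position between fluorine and methoxyl, followed by addition to F1, should give aryl ketone F3.
   - HF·pyridine releases hydroxy ketone F4.
   - The alkoxide of F4 (KHMDS, THF, −20 °C) closes the O1–C8a bond by intramolecular nucleophilic aromatic substitution of the fluoride, which is activated by the ortho acyl group. C2 is retained, giving dimethyl ether flavanone F5.
   - BCl3 (CH2Cl2, −78 °C) should cleave only the 5-methoxyl chelated to the C4 carbonyl and give 16.

2. Step 2. The delocalised anion may alkylate at the wrong terminus (the α-carbon or the alkyne terminus, the latter giving an allene), or alkylate twice. The fallback replaces the enol ether dienolate with a β-keto ester dianion, whose alkylation is reliably γ-selective; it sets out from 3 and returns at 5.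
   - The enol ether of 3 is hydrolysed (2 M aq HCl, THF, rt) to keto ester F6.
   - The dianion of F6 (NaH, then n-BuLi, THF, 0 °C) is alkylated with 4 at the terminal (γ) carbon to give prenyl keto ester F7.
   - HC(OMe)3 with catalytic H2SO4 in MeOH re-forms the (E)-enol ether conjugated with the ester and gives 5.

3. Step 7. The amine may shift the propargylic hydrogen of 6 or of the ynone product to the allene, and the β-silyloxy acid chloride may eliminate. The fallback forms the C4–C4a bond by carbonyl addition and oxidation instead of acylation; it sets out from 9 (with 6) and returns at 12.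
   - Ester 9 is reduced with DIBAL-H (CH2Cl2, −78 °C) to aldehyde F8.
   - Alkyne 6 is added to F8 under Zn(OTf)2/Et3N (toluene, rt) to give propargylic alcohol F9; the configuration of the new carbinol is irrelevant.
   - Dess–Martin periodinane (NaHCO3, CH2Cl2, 0 °C) oxidises F9 to 12.

**Further compounds**

F1 | step 9 | (3S)-3-[(tert-butyldimethylsilyl)oxy]-N-methoxy-3-(4-methoxyphenyl)-N-methylpropanamide | COc1ccc([C@@H](O[Si](C)(C)C(C)(C)C)CC(=O)N(C)OC)cc1
F2 | step 9 | 1-fluoro-3,5-dimethoxy-2-(3-methylbut-2-en-1-yl)benzene | COc1cc(F)c(CC=C(C)C)c(OC)c1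
F3 | step 9 | (3S)-3-[(tert-butyldimethylsilyl)oxy]-1-[2-fluoro-4,6-dimethoxy-3-(3-methylbut-2-en-1-yl)phenyl]-3-(4-methoxyphenyl)propan-1-one | COc1ccc([C@@H](O[Si](C)(C)C(C)(C)C)CC(=O)c2c(F)c(CC=C(C)C)c(OC)cc2OC)cc1
F4 | step 9 | (3S)-1-[2-fluoro-4,6-dimethoxy-3-(3-methylbut-2-en-1-yl)phenyl]-3-hydroxy-3-(4-methoxyphenyl)propan-1-one | COc1ccc([C@@H](O)CC(=O)c2c(F)c(CC=C(C)C)c(OC)cc2OC)cc1
F5 | step 9 | (2S)-5,7-dimethoxy-2-(4-methoxyphenyl)-8-(3-methylbut-2-en-1-yl)-2,3-dihydro-4H-chromen-4-one | COc1ccc([C@@H]2CC(=O)c3c(OC)cc(OC)c(CC=C(C)C)c3O2)cc1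
F6 | step 2 | methyl 3-oxo-6-(trimethylsilyl)hex-5-ynoate | COC(=O)CC(=O)CC#C[Si](C)(C)C
F7 | step 2 | methyl 7-methyl-3-oxo-4-[(trimethylsilyl)ethynyl]oct-6-enoate | COC(=O)CC(=O)C(CC=C(C)C)C#C[Si](C)(C)C
F8 | step 7 | (3S)-3-[(tert-butyldimethylsilyl)oxy]-3-(4-methoxyphenyl)propanal | COc1ccc([C@@H](O[Si](C)(C)C(C)(C)C)CC=O)cc1
F9 | step 7 | methyl (2E,9S)-9-[(tert-butyldimethylsilyl)oxy]-7-hydroxy-3-methoxy-9-(4-methoxyphenyl)-4-(3-methylbut-2-en-1-yl)non-2-en-5-ynoate | COc1ccc([C@@H](O[Si](C)(C)C(C)(C)C)CC(O)C#CC(CC=C(C)C)/C(OC)=C\C(=O)OC)cc1
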